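Of the X charged, about 91.1% stands as E late in both runs, at 13 mM as at 26 mM, so I ask how near a new flask comes to that plateau in its time, and that takes two times: the time allowed, and the approach time (a relaxation time) in which the gap to the plateau shrinks by a factor e.

| flask | X | remark | time |
|---|---|---|---|
| winter | 13 mM | run made earlier |  |
| midnight | 26 mM | run made earlier |  |
| south-east | 20 mM |  | 10 h |
| north | 30 mM |  | 5.0 h |

- winter (time / h: E / %, X / %): 0.500: 78.2, 21.7; 1.33: 87.1, 13.0; 2.50: 90.1, 10.0; 4.00: 90.8, 9.5; 5.00: 91.1, 8.6; 8.00: 91.0, 9.4
- midnight (time / h: E / %, X / %): 1.33: 82.0, 17.8; 2.50: 88.5, 12.2; 4.00: 90.2, 8.8; 5.00: 91.0, 9.7; 6.00: 91.5, 9.0; 8.00: 90.8, 8.6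

(standard deviation of a reading: 0.3 percentage points)

1. the winner by amount of E, in percent of the X charged; "neither" if no more than 2 percentage points parts them (south-east / north / neither)
2. how much E is there at the end, in percent of the X charged: south-east
3. how much E is there at the end, in percent of the X charged: north

- a reading or a percentage of E counts all its forms, free or not

From the gaps at the first two midnight readings I read

approach time = elapsed time / ln(first gap / second gap) = 0.934 h,

against 0.709 h from the first two winter readings, which lie earlier in their run, so the stretch of 1.32 for a doubled charge is a rough reading. I stretch it in full proportion to the charge, which is harsher than the runs show, and count the approach times inside the time allowed: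

north: N = 5.0 h / (0.934 h × 30 mM / 26 mM) = 4.64

south-east: N = 13.9

This count of turnovers puts north's estimated gap at 0.88 percentage points of the charge, below the margin, so I reckon 90.2% for north, and south-east's estimated gap lies below the scatter.

The forecast says neither, with 91% for south-east and 90.6% for north, 0.40 points above my north, on the ground that “Time to reach a given conversion therefore scales roughly with concentration”.

The flask gives neither: 91.2% in south-east, 90.8% in north.

    X ⇌ E + Q (K = 0.0330 M, k = 0.00140 s⁻¹)
    G ⇌ E, rate k2*(cs2 - [E]) while solid is left; crystals form when [E] > cs2 (solubility = 3.20 mM, k = 5.00 × 10⁻⁴ s⁻¹)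
    2 X → Z (k = 1.90 × 10⁻⁶ M⁻¹ s⁻¹)

At its 4.64 turnovers north holds X at 9.16% after 5.00 h, against 8.84% after 50.0 h, and south-east recharged at 50 mM counts 5.57 and ends with X at 8.86%. Crystals G, counted in E, hold 79.8% of the charge in north at 5.00 h, and the two runs with the low solubility of E taken away end at 70.1% in south-east and 63.4% in north, 6.7 points apart, wider than the margin of 2 points.

(All runs stem from a simulated flask for substances that don't exist, and the scatter is random.)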